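Watch the ratio of the two products. The runs and the flask to come are these:

| flask | left-handed substrate | right-handed substrate | solid reagent | protic impurity | catalyst | remark | time |
|---|---|---|---|---|---|---|---|
| summer | 10 mM | 10 mM | 11 mM | 2 mM | 0.10 mM | run made earlier |  |
| winter | 10 mM | 10 mM | 11 mM | 2 mM | 0.40 mM | run made earlier |  |
| dawn | 10 mM | 10 mM | 11 mM | 3 mM | 0.20 mM | run made earlier |  |
| flask | 10 mM | 10 mM | 11.0 mM | 2.00 mM | 0.20 mM |  | 1.5 h |

| run | time / min | left-handed product / % | right-handed product / % | left-handed substrate / % |
|---|---|---|---|---|
| summer | 10.0 | 1.6 | 0.6 | 49.9 |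
| summer | 20.0 | 2.0 | 3.5 | 46.6 |
| summer | 30.0 | 6.0 | 2.0 | 45.6 |
| summer | 40.0 | 5.0 | 3.6 | 44.3 |
| summer | 50.0 | 8.1 | 4.8 | 43.8 |
| summer | 60.0 | 9.7 | 5.3 | 43.3 |
| summer | 80.0 | 13.7 | 7.6 | 41.0 |
| winter | 6.00 | 1.6 | 1.2 | 48.8 |
| winter | 8.00 | 1.5 | 2.0 | 48.4 |
| winter | 12.0 | 1.9 | 1.2 | 47.9 |
| winter | 20.0 | 1.9 | 3.5 | 48.5 |
| winter | 30.0 | 5.2 | 3.5 | 45.3 |
| winter | 50.0 | 8.8 | 4.8 | 43.1 |
| winter | 80.0 | 15.7 | 9.7 | 36.8 |
| dawn | 6.00 | 0 | 0.4 | 50.1 |
| dawn | 10.0 | 2.2 | 0 | 48.0 |
| dawn | 20.0 | 3.5 | 1.7 | 47.0 |
| dawn | 40.0 | 7.4 | 4.3 | 44.5 |
| dawn | 80.0 | 13.3 | 9.1 | 37.7 |

(scatter of a reading: 1 percentage point)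

- catalyst is single-handed; left-handed substrate and right-handed substrate are mirror images of each other, charged as a racemate, each of them at the stated concentration
- given per volume of solution although it is solid: solid reagent
- steps under discussion: left-handed substrate <-> right-handed substrate; partner + protic impurity -> quenched reagent; partner + catalyst + left-handed substrate -> catalyst + left-handed product; partner + catalyst + right-handed substrate -> catalyst + right-handed product; solid reagent <-> partner
- at the start none of the solid reagent is in solution
- an excess is the difference of the two amounts in percent of their sum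
- an excess is below zero if the other one leads

* excess of left-handed product over right-handed product in the product at 10 min
* excess of left-handed product over right-handed product in the product at 1.5 h
* part of the left-handed substrate and right-handed substrate charged together that has reacted at 1.5 h

Each reading scatters by 1 percentage point, so I start from the last reading of each run, at 80.0 min. Added over the three runs, left-handed product makes 42.7% and right-handed product 26.4%, which gives an excess of 23.6%.

That reading of the catalyst's preference holds if the two substrates stay level, so I put the answer back in. On average 23.0% has reacted, so level substrates put left-handed substrate at 38.5%, and the readings average 38.5%. Without exchange between the substrates, right-handed substrate would lead by 5.4 points. I therefore make no correction and take one excess for both 10 min and 1.5 h.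

For the reacted part, I note that the summer run at 0.10 mM of catalyst reached 21.3% and the winter run at 0.40 mM reached 25.4%. The flask's 0.20 mM lies between them, so I stretch the average in proportion to time and get 25.9%.

The weak link is the excess, which rests on three pairs of readings. Adding the pair before the last from each run raises the ratio to 1.68, and this is the split I carry: left-handed product formed per right-handed product formed. While the substrates stay level, I read it as a selectivity factor. It gives an excess of 25.4%, and that is my number for both times.

The forecast says 24%, 23% and 26% reacted, on the ground that “racemisation is keeping up, so the excess should stay roughly constant over time”. Its excesses lie below mine.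

The flask gives 25.3% at 10 min, 25.0% at 1.5 h and 24.8% reacted, so the forecast is right within its tolerance.

    left-handed substrate ⇌ right-handed substrate (k = 0.0560 min⁻¹)
    partner + protic impurity → quenched reagent (k = 5.40 L mol⁻¹ min⁻¹)
    partner + catalyst + left-handed substrate → catalyst + left-handed product (k = 5.40 × 10⁵ L² mol⁻² min⁻¹)
    partner + catalyst + right-handed substrate → catalyst + right-handed product (k = 3.20 × 10⁵ L² mol⁻² min⁻¹)
    solid reagent ⇌ partner, rate k5*(cs5 - [partner]) while solid is left; crystals form when [partner] > cs5 (solubility = 0.410 mM, k = 0.150 min⁻¹)

At 1.5 h, the catalysed step uses left-handed substrate at 0.082 of the rate of the forward step to right-handed substrate alone. The flask then holds 37.3% left-handed and 37.9% right-handed substrate. The split turns 24.8% reacted into 15.5% left-handed product, and the flask holds 15.5%. The neighbour charged with 0.050 mM of catalyst reacts 19.1% at an excess of 25.1%; the split turns that into 12.0%, and that neighbour holds 12.0%.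

The earlier runs and the new flask are calculated for substances that don't exist, and the scatter is random.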